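**Retrosynthetic overview**
1. The target 10 is ring A (4-methoxyphenyl)–C7…C1–ring B (2,4-dihydroxy-3-methoxyphenyl) with a ketone at C3. It is cut between chain C1 and C1′ of ring B, giving vinyl ketone 7 and 2-methoxybenzene-1,3-diol 8, which are joined without protecting groups in the last step.
2. Enabling feature: C1′ of ring B is ortho to the C2′ hydroxyl and para to the C4′ hydroxyl, so it is the doubly activated C4 of 8 (C4 and C6 are equivalent through the mirror plane through C2 and C5). Chain C1 is β to the C3 ketone, so it is the electrophilic terminus of an enone. O2′ lies 1,5 to C3, so the adduct can rest as a six-membered chroman ketal (O2′, C2′, C1′, C1, C2, C3).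
3. 7 comes from Weinreb amide 4 and vinylmagnesium bromide 5; 4 comes from 5-(4-methoxyphenyl)pentanoic acid 1.
4. Ring order: rings A and B are purchased. The only ring formed is the temporary dihydropyran ring of ketal 9, closed after the C1–C1′ bond forms and reopened in the same flask (step 3).

Key step: step 3

Assumption: 10 is drawn and isolated as the open keto phenol, its 2-hydroxychroman ring-chain tautomer being regarded as the same compound; 1, 2, 5 and 8 are taken as commercially available.

**Step 1**
Reactants: 1 5-(4-methoxyphenyl)pentanoic acid; 2 N,O-dimethylhydroxylamine hydrochloride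
Product: 4 N-methoxy-5-(4-methoxyphenyl)-N-methylpentanamide, via acyl imidazole 3 (not isolated)
Conditions: CDI (1.1 equiv), CH2Cl2, rt, 1 h; then 2 (1.3 equiv), rt, 12 h
Reagents that add atoms: N,O-dimethylhydroxylamine hydrochloride (CNOC.Cl); 1,1'-carbonyldiimidazole (O=C(n1ccnc1)n1ccnc1)
Why: This carbonyldiimidazole-mediated amide coupling should convert the acid into acyl imidazole 3 with loss of CO2 (the imidazolyl group of the reagent is carried in 3 only and leaves again as imidazole), after which aminolysis by N,O-dimethylhydroxylamine, freed from its hydrochloride by the imidazole formed, should give the Weinreb amide 4.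

**Step 2**
Reactants: 4 N-methoxy-5-(4-methoxyphenyl)-N-methylpentanamide; 5 vinylmagnesium bromide
Product: 7 7-(4-methoxyphenyl)hept-1-en-3-one, via magnesium chelate 6 (not isolated)
Conditions: 5 (1.5 equiv, THF), THF, −10 to 0 °C, 1 h; inverse quench into 2 M aq HCl/Et2O, 0 °C; used at once or stored cold with a trace of BHT
Reagents that add atoms: vinylmagnesium bromide (C=C[Mg]Br)
Why: In this Weinreb ketone synthesis the five-membered N-methoxy magnesium chelate 6 should resist a second addition until the quench, and the inverse acidic quench keeps the liberated N,O-dimethylhydroxylamine protonated so that it cannot add to the vinyl ketone.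

**Step 3**
Reactants: 7 7-(4-methoxyphenyl)hept-1-en-3-one; 8 2-methoxybenzene-1,3-diol
Product: 10 1-(2,4-dihydroxy-3-methoxyphenyl)-7-(4-methoxyphenyl)heptan-3-one, via chroman methyl ketal 9 (not isolated)
Conditions: 8 (3 equiv), HC(OMe)3 (1.5 equiv), H2SO4 (5 mol %), MeOH, 0 °C, 7 added over 2 h, then rt, 16 h; then THF/2 M aq HCl, rt, 2 h
Reagents that add atoms: methanol (CO); water (O)
Why: Protonation of enone 7 (or ionisation of its methanol ketal) gives an oxocarbenium-type acceptor whose terminal CH2 is attacked by C4 of 8 in a Friedel–Crafts conjugate addition, and the keto phenol so formed is captured by its ortho hydroxyl and methanol as the mixed cyclic ketal 9 (methanol supplies its 2-OMe group and the original carbonyl oxygen leaves as water), which aqueous acid reopens to 10 with water supplying the ketone oxygen. The closest known reaction type is the acid-catalysed condensation of trimethylhydroquinone with methyl vinyl ketone in methanol/trimethyl orthoformate to a 2-methoxy-2-methylchroman, together with acid-catalysed additions of phenols to methyl vinyl ketone. The temporary dihydropyran ring closes by 6-exo-trig attack of the phenolic oxygen on the protonated C3 carbonyl and is opened again in the same flask. The only new stereocentre, the ketal carbon C2 of 9, forms without control as a racemate and is erased on hydrolysis, so the achiral target carries no stereochemical burden. Site selectivity rests on the substrate: C4 and C6 of 8 are equivalent and each is ortho to one hydroxyl and para to the other, C5 is meta to both, O-alkylation is reversible under acid and funnels to the C-adduct, and ring A of 7, bearing one methoxy group and a blocked para position, cannot compete. Mono-alkylation should be secured by the excess of 8 and the slow addition of 7, while methanol intercepts the cyclic oxocarbenium faster than a second arene could.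

**Compound list**
1 | 5-(4-methoxyphenyl)pentanoic acid | COc1ccc(CCCCC(=O)O)cc1 | starting material
2 | N,O-dimethylhydroxylamine hydrochloride | CNOC.Cl | starting material
3 | 1-(1H-imidazol-1-yl)-5-(4-methoxyphenyl)pentan-1-one (acyl imidazole, not isolated) | COc1ccc(CCCCC(=O)n2ccnc2)cc1 | intermediate
4 | N-methoxy-5-(4-methoxyphenyl)-N-methylpentanamide | COc1ccc(CCCCC(=O)N(C)OC)cc1 | intermediate
5 | vinylmagnesium bromide | C=C[Mg]Br | starting material
6 | bromomagnesium alkoxide of the tetrahedral adduct, N,O-chelated (not isolated) | COc1ccc(CCCCC(C=C)(O[Mg]Br)N(C)OC)cc1 | intermediate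
7 | 7-(4-methoxyphenyl)hept-1-en-3-one | COc1ccc(CCCCC(=O)C=C)cc1 | intermediate
8 | 2-methoxybenzene-1,3-diol | COc1c(O)cccc1O | starting material
9 | racemic 2,8-dimethoxy-2-[4-(4-methoxyphenyl)butyl]-3,4-dihydro-2H-chromen-7-ol (not isolated) | COc1ccc(CCCCC2(OC)CCc3ccc(O)c(OC)c3O2)cc1 | intermediate
10 | 1-(2,4-dihydroxy-3-methoxyphenyl)-7-(4-methoxyphenyl)heptan-3-one (CNP0165192.0) | COc1ccc(CCCCC(=O)CCc2ccc(O)c(OC)c2O)cc1 | target

**Step count and risks**
Total step count: 3. Longest linear sequence: 3 steps (1 → 4 → 7 → 10).

Steps most likely to fail, in order of risk:

Step 3. What may go wrong: a second conjugate addition onto the still electron-rich ring of the product, acid-induced oligomerisation of the vinyl ketone, or incomplete reopening of the ketal. The fallback forms the same C1–C1′ bond by cross-coupling at a higher oxidation level. Setting out from 8, mono-iodination (NIS, MeCN, −20 °C) should give 4-iodo-2-methoxybenzene-1,3-diol F1. A Heck reaction of F1 with enone 7 under ligand-free phase-transfer conditions (Pd(OAc)2, NaHCO3, Bu4NCl, DMF, 60 °C) should give (E)-1-(2,4-dihydroxy-3-methoxyphenyl)-7-(4-methoxyphenyl)hept-1-en-3-one F2, the site of arylation being fixed by the iodine. Hydrogenation of the C1=C2 double bond (H2, 1 atm, Pd/C, EtOAc, rt) comes back to the route at 10.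

Step 2. What may go wrong: conjugate addition of liberated N,O-dimethylhydroxylamine or of excess Grignard reagent to the vinyl ketone during the quench, and polymerisation of the enone on concentration. The fallback reaches the enone by oxidation of a storable allylic alcohol. Setting out from 4, reduction with i-Bu2AlH (THF, −78 °C) should give 5-(4-methoxyphenyl)pentanal F3. Addition of 5 (THF, −78 °C) should give racemic 7-(4-methoxyphenyl)hept-1-en-3-ol F4. Oxidation (2-iodoxybenzoic acid, EtOAc, 75 °C) just before the key step comes back to the route at 7.

Step 1. What may go wrong: stalling at the acyl imidazole because the amine is delivered as its hydrochloride, with hydrolysis back to the acid on work-up. The fallback bypasses the amide. Setting out from 1, reduction with BH3·THF (THF, 0 °C to rt) should give 5-(4-methoxyphenyl)pentan-1-ol F5. Oxidation (2-iodoxybenzoic acid, EtOAc, 75 °C) should give 5-(4-methoxyphenyl)pentanal F3, which is carried on as in the fallback of step 2 through the allylic alcohol F4 and comes back to the route at 7.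

**Further compounds**
F1 | step 3 | 4-iodo-2-methoxybenzene-1,3-diol | COc1c(O)ccc(I)c1O
F2 | step 3 | (E)-1-(2,4-dihydroxy-3-methoxyphenyl)-7-(4-methoxyphenyl)hept-1-en-3-one | COc1ccc(CCCCC(=O)/C=C/c2ccc(O)c(OC)c2O)cc1
F3 | step 2 | 5-(4-methoxyphenyl)pentanal | COc1ccc(CCCCC=O)cc1
F4 | step 2 | racemic 7-(4-methoxyphenyl)hept-1-en-3-ol | COc1ccc(CCCCC(O)C=C)cc1
F5 | step 1 | 5-(4-methoxyphenyl)pentan-1-ol | COc1ccc(CCCCCO)cc1
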